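## Retrosynthetic overview

- **Feature:** ring B (C5–C10) carries oxygen on C6 and C9, para to each other, and methyl groups on C8 and C10 on either side of C9. This is the substitution pattern of 2,6-dimethyl-1,4-benzoquinone, so ring B is bought.
- **Ring A:** an asymmetric Diels–Alder reaction of the quinone C5=C10 alkene with (E)-2-silyloxypenta-1,3-diene forms C1–C10 and C4–C5 and the quaternary C10. Saegusa–Ito oxidation and cuprate addition then give C4Me2, enol triflate reduction clears C2, equilibration sets C5 and C8, and α-face hydride sets C6.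
- **Side chain:** the C9 ketone becomes the C9=C11 alkene and then the 9α,11-epoxide, which dilithiated methallyl alcohol opens at C11 (C11–C12 bond).
- **Rings C and D:** Sharpless epoxidation fixes C13, and the 9α-hydroxyl opens the 13,16-epoxide 5-exo with inversion to close ring C (O, C9, C11, C12, C13). Endo-cycloisomerisation of the ethynyl/CH2OH pair on C13 closes ring D (C13, C14, C15, O, C16) and gives the C14=C15 enol ether last.
- **Order of rings:** B (purchased), A (step 2), C (step 18), D (step 19).

Key step: step 2

Remark on numbering: labdane numbering is used for all intermediates. β is the face of the C10 methyl group and α the opposite face.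

Assumption: the (R)-configured oxazaborolidinium ion is taken to leave the α face of the bound C5=C10 alkene open, by analogy with acrylate dienophiles held by the same α-C–H···O contact. If the adduct proves antipodal, the equally available (S)-catalyst is used and nothing else changes.

## Route

Step 1
Reactants: 1 (E)-pent-3-en-2-one
Product: 2 (E)-2-(tert-butyldimethylsilyloxy)penta-1,3-diene
Conditions: TBSOTf, Et3N, Et2O, 0 °C
Reagents that add atoms: tert-butyldimethylsilyl trifluoromethanesulfonate, CC(C)(C)[Si](C)(C)OS(=O)(=O)C(F)(F)F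
Why: Soft enolisation with a silyl triflate and a tertiary amine takes the α′-methyl proton of the enone under kinetic control, which gives the cross-conjugated 2-silyloxydiene and leaves the E alkene as it is.

Step 2
Reactants: 2 (E)-2-(tert-butyldimethylsilyloxy)penta-1,3-diene; 3 2,6-dimethyl-1,4-benzoquinone
Product: 4 cis-fused ene-dione cycloadduct (5β-H, 10β-methyl, 4α-methyl; C6 and C9 ketones, C7=C8 alkene, C2=C3 TBS enol ether)
Conditions: (R)-3,3-diphenyl-1-(2-methylphenyl)tetrahydro-1H,3H-pyrrolo[1,2-c][1,3,2]oxazaborole (20 mol %), HN(SO2CF3)2 (18 mol %), CH2Cl2, −78 °C; Et3N quench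
Reagents that add atoms: none
Why: The N-protonated oxazaborolidine binds the C6 carbonyl oxygen of 3 (flanked by two CH groups, hence less hindered, and made more basic by the two β-methyl groups) with an α-C–H···O contact, and the diene adds in a concerted but asynchronous [4+2] cycloaddition in which C1–C10 bond formation runs ahead of C4–C5. The closest known reaction type is the oxazaborolidinium-catalysed Diels–Alder reaction of 2-silyloxydienes with methyl-substituted 1,4-benzoquinones, and the Lewis acid-induced orientation of 2,6-dimethylbenzoquinone towards 1-substituted dienes is the regiochemical precedent. Ring A is closed by an intermolecular six-membered cycloaddition, suprafacial on both partners, across the C5=C10 alkene. C10 (β-methyl) is fixed by the catalyst, whose aryl group covers one face of the bound enone so that the diene arrives from the α face; C5 follows from suprafacial addition (5β-H cis to the C10 methyl) and C4 from the endo transition state of the E diene (4α-methyl, H4 cis to H5). The step needs the CH2 terminus of the diene (largest HOMO coefficient, reinforced by the 2-silyloxy and the 4-methyl group) to bond to C10, which is secured because C10 is the β carbon of the activated C6 enone, and no site selectivity is needed because both quinone alkenes are equivalent. C4 is later made achiral and C5 is later epimerised, so only C10 has to be right here.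

Step 3
Reactants: 4 cis-fused ene-dione cycloadduct
Product: 5 cis-fused 6,9-dione (C7–C8 saturated, C8 epimer mixture, TBS enol ether kept)
Conditions: Zn dust, AcOH, THF, 0 °C, short contact time
Reagents that add atoms: none
Why: Dissolving-metal conjugate reduction (Zn/AcOH) of an ene-dione is much faster than attack on the isolated carbonyl groups or, at short contact time, protonolysis of the TBS enol ether; C8 arises as an epimer mixture that is levelled in step 4.

Step 4
Reactants: 5 cis-fused 6,9-dione
Product: 6 trans-fused 6,9-dione (5α-H, 8α-methyl, 10β-methyl, 4α-methyl)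
Conditions: DBU (0.5 equiv), toluene, 23 → 50 °C, argon
Reagents that add atoms: none
Why: Amidine-base epimerisation through the C5=C6 and C8=C9 enolates: reprotonation of C5 anti to the axial C10 methyl gives the trans-decalindione, which with its equatorial 8α- and 4α-methyl groups should also be the thermodynamic isomer, while C10 and C4 cannot enolise.

Step 5
Reactants: 6 trans-fused 6,9-dione
Product: 7 6β-hydroxy-9-ketone (axial alcohol, TBS enol ether kept)
Conditions: LiBH(s-Bu)3 (1.1 equiv), THF, −78 °C; then NaOH aq, H2O2, 0 °C
Reagents that add atoms: none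
Why: Bulky trialkylborohydride reduction: the C9 carbonyl is shielded by quaternary C10 and by C8, so only C6 reacts, and hydride comes along the equatorial α trajectory away from the axial C10 methyl to leave the axial 6β-alcohol, as with 6-oxo-5α-steroids and 6-oxolabdanes.

Step 6
Reactants: 7 6β-hydroxy-9-ketone
Product: 8 6β-triethylsilyl ether
Conditions: TESOTf, 2,6-lutidine, CH2Cl2, −78 → 0 °C
Reagents that add atoms: triethylsilyl trifluoromethanesulfonate, CC[Si](CC)(CC)OS(=O)(=O)C(F)(F)F
Why: Silyl triflate/lutidine silylation covers even an axial secondary alcohol at low temperature, the weak base does not enolise the hindered C9 ketone, and the small TES group keeps ring A as open as possible for step 8.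

Step 7
Reactants: 8 6β-triethylsilyl ether
Product: 9 ring A enone (C2 ketone, C3=C4 alkene bearing the C4 methyl)
Conditions: Pd(OAc)2 (1.05 equiv), MeCN, 23 → 40 °C
Reagents that add atoms: none
Why: Saegusa–Ito oxidation: divalent palladium converts the silyl enol ether into the C3-bound oxo-allyl species and β-hydride elimination can only use H4, because the other α carbon (C1) adjoins quaternary C10, so the C3=C4 enone is the only product and the C4 stereocentre is erased.

Step 8
Reactants: 9 ring A enone
Product: 11 C2=C3 enol triflate with the 4,4-dimethyl group, via lithium enolate 10 (not isolated)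
Conditions: Me2CuLi (from MeLi and CuBr·SMe2), Et2O, −20 → 0 °C; then PhNTf2, THF/DMPU, 0 → 23 °C
Reagents that add atoms: lithium dimethylcuprate, [Li+].C[Cu-]C; N-phenylbis(trifluoromethanesulfonimide), O=S(=O)(C(F)(F)F)N(c1ccccc1)S(=O)(=O)C(F)(F)F
Why: Gilman cuprate 1,4-addition to a β,β-disubstituted cyclohexenone with a 1,3-related axial methyl group is the isophorone case, both faces of C4 give the same gem-dimethyl product so the less encumbered α face can be used, the hindered C9 ketone is spared, and the regiodefined enolate is caught by N-phenyltriflimide.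

Step 9
Reactants: 11 C2=C3 enol triflate
Product: 12 C2=C3 alkene
Conditions: Pd(OAc)2 (5 mol %), PPh3 (10 mol %), HCO2H, Et3N, DMF, 60 °C
Reagents that add atoms: none
Why: Palladium-catalysed formate hydrogenolysis of a vinyl triflate: zerovalent palladium inserts into the C2–O bond, formate delivers hydride with loss of CO2, and ketone and silyl ether are not touched.

Step 10
Reactants: 12 C2=C3 alkene
Product: 14 6β-hydroxy-11-nordriman-9-one (trans-decalin; 4,4,8α,10β-tetramethyl), via saturated silyl ether 13 (not isolated)
Conditions: H2 (1 atm), Pd/C, EtOH, 23 °C; then 1 M HCl added to the filtrate, 23 °C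
Reagents that add atoms: none
Why: Heterogeneous hydrogenation saturates the cis-disubstituted C2=C3 alkene while the hindered C9 ketone stays, and dilute acid then cleaves the TES ether without risk for C5, C6 and C10 or for the equatorial C8 methyl.

Step 11
Reactants: 14 6β-hydroxy-11-nordriman-9-one
Product: 15 drim-9(11)-en-6β-ol (exocyclic C9=C11 alkene)
Conditions: Ph3PCH3Br (5 equiv), KOt-Bu (4.8 equiv), toluene, reflux
Reagents that add atoms: methyltriphenylphosphonium bromide, C[P+](c1ccccc1)(c1ccccc1)c1ccccc1.[Br-]
Why: Wittig methylenation with the lithium-free ylide in hot toluene is the variant that works for 2,2,6-trisubstituted cyclohexanones; excess ylide carries the C6 hydroxyl as its alkoxide, and any enolisation returns the favoured equatorial 8α-methyl.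

Step 12
Reactants: 15 drim-9(11)-en-6β-ol
Product: 16 9α,11-epoxydriman-6β-ol (spiro-epoxide, oxygen axial on the α face)
Conditions: dimethyldioxirane (1.1 equiv), acetone, 0 °C
Reagents that add atoms: dimethyldioxirane, CC1(C)OO1
Why: Dioxirane epoxidation under neutral conditions: the β face of the C9=C11 alkene is covered by the adjacent axial C10 methyl, so oxygen is delivered from the α face and C9 gets its axial α C–O bond with C11 equatorial (β).

Step 13
Reactants: 16 9α,11-epoxydriman-6β-ol; 17 2-methylprop-2-en-1-ol
Product: 19 15-norlabd-13(16)-ene-6β,9α,14-triol, via dilithio alkoxide 18 (not isolated)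
Conditions: 17 (4 equiv), n-BuLi (8 equiv), TMEDA, Et2O, 0 → 23 °C; then 16, THF, −78 → 23 °C
Reagents that add atoms: none
Why: SN2 opening of a terminal spiro-epoxide by an allyllithium: the dilithiated methallyl alcohol attacks the unsubstituted C11, so the C9–O bond and its configuration are kept and the 2-substituted allylic alcohol is installed in one operation.

Step 14
Reactants: 19 15-norlabd-13(16)-ene-6β,9α,14-triol
Product: 20 (13R)-13,16-epoxy-15-norlabdane-6β,9α,14-triol
Conditions: Ti(OiPr)4 (0.2 equiv), D-(−)-diisopropyl tartrate (0.24 equiv), t-BuOOH (decane), 4 Å molecular sieves, CH2Cl2, −20 °C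
Reagents that add atoms: tert-butyl hydroperoxide, CC(C)(C)OO
Why: Katsuki–Sharpless asymmetric epoxidation of a 2-substituted allylic alcohol is reagent-controlled: D-(−)-tartrate delivers oxygen to the face that gives the (13R)-epoxide independently of the remote decalin, and the hindered C6 and C9 hydroxyls are not allylic and stay spectators.

Step 15
Reactants: 20 (13R)-13,16-epoxy-15-norlabdane-6β,9α,14-triol
Product: 21 13,16-epoxy-6β,9α-dihydroxy-15-norlabdan-14-al (C13 arranged as in 20; the descriptor becomes S by priority change only)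
Conditions: TEMPO (0.1 equiv), PhI(OAc)2 (1.1 equiv), CH2Cl2, 0 → 23 °C
Reagents that add atoms: none
Why: Oxoammonium (TEMPO/PhI(OAc)2) oxidation takes primary alcohols and leaves alone the axial 6β-hydroxyl, flanked by two syn-axial methyl groups, and the tertiary 9-hydroxyl; the aldehyde has no α hydrogen, so C13 cannot epimerise.

Step 16
Reactants: 21 epoxy aldehyde
Product: 22 (13R)-13,16-epoxylabd-14-yne-6β,9α-diol
Conditions: dimethyl (1-diazo-2-oxopropyl)phosphonate, K2CO3, MeOH, 0 → 23 °C
Reagents that add atoms: dimethyl (1-diazo-2-oxopropyl)phosphonate, COP(=O)(OC)C(=[N+]=[N-])C(C)=O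
Why: Seyferth–Gilbert homologation with the Ohira–Bestmann reagent turns the non-enolisable epoxy aldehyde into the terminal alkyne (C14≡C15) under mild carbonate conditions that do not open the epoxide.

Step 17
Reactants: 22 (13R)-13,16-epoxylabd-14-yne-6β,9α-diol
Product: 23 (13R)-6β-acetoxy-13,16-epoxylabd-14-yn-9α-ol
Conditions: Ac2O, DMAP, pyridine, 40 °C
Reagents that add atoms: acetic anhydride, CC(=O)OC(C)=O
Why: DMAP-catalysed acetylation reaches the hindered secondary 6β-hydroxyl on gentle warming whereas the tertiary axial 9α-hydroxyl is not acylated, so the acetate is in place before the sensitive end game.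

Step 18
Reactants: 23 (13R)-6β-acetoxy-13,16-epoxylabd-14-yn-9α-ol
Product: 24 (13S)-6β-acetoxy-9α,13-epoxylabd-14-yn-16-ol (ring C closed; C13 bears ethynyl and CH2OH)
Conditions: camphor-10-sulfonic acid (0.1 equiv), CH2Cl2, −20 → 0 °C
Reagents that add atoms: none
Why: Acid-catalysed epoxy-alcohol cyclisation: the 9α-hydroxyl attacks the fully substituted propargylic C13 in the 5-exo-tet mode, favoured by ring size and by charge build-up, from the side opposite to the departing oxygen, so that inversion translates the (13R)-epoxide into the (13S)-oxolane and sets the C16 hydroxyl free.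

Step 19
Reactants: 24 (13S)-6β-acetoxy-9α,13-epoxylabd-14-yn-16-ol
Product: 25 (13S)-6β-acetoxy-9α,13:15,16-diepoxylabd-14-ene (target)
Conditions: Mo(CO)6 (0.25 equiv), Et3N, Et2O, hν (350 nm), 23 °C; chromatography on Et3N-deactivated silica
Reagents that add atoms: none
Why: Alkynol endo-cycloisomerisation: photogenerated Et3N·Mo(CO)5 (zerovalent molybdenum) converts the terminal alkyne into a vinylidene complex whose electrophilic C15 is attacked by the C16 hydroxyl, and an amine-mediated proton shift releases the 2,3-dihydrofuran under basic conditions that enol ether and acetate tolerate, with no stereocentre touched.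

## Compound list

1 | (E)-pent-3-en-2-one | C/C=C/C(C)=O | starting material
2 | (E)-2-(tert-butyldimethylsilyloxy)penta-1,3-diene | C=C(O[Si](C)(C)C(C)(C)C)/C=C/C | intermediate
3 | 2,6-dimethyl-1,4-benzoquinone | CC1=CC(=O)C=C(C)C1=O | starting material
4 | cis-fused ene-dione cycloadduct (5β-H, 10β-Me, 4α-Me, C2 TBS enol ether) | O=C1C=C(C)C(=O)[C@@]2(C)CC(O[Si](C)(C)C(C)(C)C)=C[C@@H](C)[C@@H]12 | intermediate
5 | cis-fused 6,9-dione (C8 epimer mixture) | O=C1CC(C)C(=O)[C@@]2(C)CC(O[Si](C)(C)C(C)(C)C)=C[C@@H](C)[C@@H]12 | intermediate
6 | trans-fused 6,9-dione (5α-H, 8α-Me) | O=C1C[C@@H](C)C(=O)[C@@]2(C)CC(O[Si](C)(C)C(C)(C)C)=C[C@@H](C)[C@H]12 | intermediate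
7 | 6β-hydroxy-9-ketone | O[C@@H]1C[C@@H](C)C(=O)[C@@]2(C)CC(O[Si](C)(C)C(C)(C)C)=C[C@@H](C)[C@H]12 | intermediate
8 | 6β-triethylsilyl ether | CC[Si](CC)(CC)O[C@@H]1C[C@@H](C)C(=O)[C@@]2(C)CC(O[Si](C)(C)C(C)(C)C)=C[C@@H](C)[C@H]12 | intermediate
9 | ring A enone (2-oxo, C3=C4) | CC[Si](CC)(CC)O[C@@H]1C[C@@H](C)C(=O)[C@@]2(C)CC(=O)C=C(C)[C@H]12 | intermediate
10 | lithium enolate (C2=C3, 4,4-dimethyl) | [Li+].CC[Si](CC)(CC)O[C@@H]1C[C@@H](C)C(=O)[C@@]2(C)CC([O-])=CC(C)(C)[C@H]12 | intermediate
11 | C2=C3 enol triflate | CC[Si](CC)(CC)O[C@@H]1C[C@@H](C)C(=O)[C@@]2(C)CC(OS(=O)(=O)C(F)(F)F)=CC(C)(C)[C@H]12 | intermediate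
12 | C2=C3 alkene | CC[Si](CC)(CC)O[C@@H]1C[C@@H](C)C(=O)[C@@]2(C)CC=CC(C)(C)[C@H]12 | intermediate
13 | saturated silyl ether | CC[Si](CC)(CC)O[C@@H]1C[C@@H](C)C(=O)[C@@]2(C)CCCC(C)(C)[C@H]12 | intermediate
14 | 6β-hydroxy-11-nordriman-9-one | O[C@@H]1C[C@@H](C)C(=O)[C@@]2(C)CCCC(C)(C)[C@H]12 | intermediate
15 | drim-9(11)-en-6β-ol | O[C@@H]1C[C@@H](C)C(=C)[C@@]2(C)CCCC(C)(C)[C@H]12 | intermediate
16 | 9α,11-epoxydriman-6β-ol | O[C@@H]1C[C@@H](C)[C@]2(CO2)[C@@]3(C)CCCC(C)(C)[C@H]13 | intermediate
17 | 2-methylprop-2-en-1-ol | C=C(C)CO | starting material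
18 | dilithiated 2-methylprop-2-en-1-ol | [Li+].[Li+].[CH2-]C(=C)C[O-] | intermediate
19 | 15-norlabd-13(16)-ene-6β,9α,14-triol | O[C@@H]1C[C@@H](C)[C@](O)(CCC(=C)CO)[C@@]2(C)CCCC(C)(C)[C@H]12 | intermediate
20 | (13R)-13,16-epoxy-15-norlabdane-6β,9α,14-triol | O[C@@H]1C[C@@H](C)[C@](O)(CC[C@@]3(CO)CO3)[C@@]2(C)CCCC(C)(C)[C@H]12 | intermediate
21 | 13,16-epoxy-6β,9α-dihydroxy-15-norlabdan-14-al | O[C@@H]1C[C@@H](C)[C@](O)(CC[C@@]3(C=O)CO3)[C@@]2(C)CCCC(C)(C)[C@H]12 | intermediate
22 | (13R)-13,16-epoxylabd-14-yne-6β,9α-diol | O[C@@H]1C[C@@H](C)[C@](O)(CC[C@@]3(C#C)CO3)[C@@]2(C)CCCC(C)(C)[C@H]12 | intermediate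
23 | (13R)-6β-acetoxy-13,16-epoxylabd-14-yn-9α-ol | CC(=O)O[C@@H]1C[C@@H](C)[C@](O)(CC[C@@]3(C#C)CO3)[C@@]2(C)CCCC(C)(C)[C@H]12 | intermediate
24 | (13S)-6β-acetoxy-9α,13-epoxylabd-14-yn-16-ol | CC(=O)O[C@@H]1C[C@@H](C)[C@]2(CC[C@@](CO)(C#C)O2)[C@@]2(C)CCCC(C)(C)[C@H]12 | intermediate
25 | (13S)-6β-acetoxy-9α,13:15,16-diepoxylabd-14-ene (CNP0242014.3) | CC(=O)O[C@@H]1C[C@@H](C)[C@]2(CC[C@@]3(C=COC3)O2)[C@@]2(C)CCCC(C)(C)[C@H]12 | target

## Step count and risks

Total step count: 19. Longest linear sequence: 19 steps, from (E)-pent-3-en-2-one.

Steps most likely to fail: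

1. **Step 2.** Enantiofacial discrimination at the trisubstituted quinone alkene may be incomplete. Acid-induced Mukaiyama–Michael addition and desilylation of the diene may also compete with ring closure.
   - The fallback sets out from 2 and 3.
   - The cycloaddition is run with the achiral Lewis acid BF3·OEt2 (CH2Cl2, −78 °C), which binds the same unhindered C6 carbonyl and therefore keeps the orientation.
   - It gives 4 as a racemate with its mirror image, the ent-cycloadduct F1.
   - The antipodes are separated by preparative chromatography on a chiral stationary phase, so the absolute configuration comes from resolution instead of catalysis. The route is re-entered at 4.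

2. **Step 13.** The hard, aggregated dilithio reagent may isomerise the spiro-epoxide to an allylic alcohol by deprotonation, or may substitute too slowly at the neopentyl-type C11.
   - The fallback sets out from 16.
   - One-carbon homologation with excess dimethylsulfonium methylide (trimethylsulfonium iodide, n-BuLi, THF, −10 → 23 °C) gives the 9α-hydroxy-9-vinyl compound F2.
   - Hydroboration of its terminal alkene with 9-BBN-H (excess, THF) gives the B-alkyl-9-BBN borane F3.
   - F3 is coupled in the same flask with commercial 2-bromoprop-2-en-1-ol (Pd(dppf)Cl2, Cs2CO3, DMF/THF/H2O, 50 °C; B-alkyl Suzuki–Miyaura coupling). The C12–C13 bond is made instead of C11–C12, and the route is re-entered at 19.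

3. **Step 19.** Vinylidene formation next to the fully substituted C13 may be slow, and the acid-labile enol ether may be lost during isolation by ring opening to the furan.
   - The fallback sets out from 24.
   - Anti-Markovnikov hydroboration of the alkyne with dicyclohexylborane followed by NaBO3 oxidation gives the C15 aldehyde, which closes onto the C16 hydroxyl as the C15 lactol F4 (C15 epimers).
   - Mesylation with elimination in the same flask (MsCl, excess Et3N, CH2Cl2, 0 → 40 °C) gives the C14=C15 enol ether. The route comes back at 25.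

## Further compounds

F1 | step 2 | ent-cycloadduct (mirror image of 4) | O=C1C=C(C)C(=O)[C@]2(C)CC(O[Si](C)(C)C(C)(C)C)=C[C@H](C)[C@H]12
F2 | step 13 | 9α-hydroxy-9-vinyl compound (C11=C12) | O[C@@H]1C[C@@H](C)[C@](O)(C=C)[C@@]2(C)CCCC(C)(C)[C@H]12
F3 | step 13 | B-alkyl-9-BBN borane (boron on C12) | O[C@@H]1C[C@@H](C)[C@](O)(CCB3C4CCCC3CCC4)[C@@]2(C)CCCC(C)(C)[C@H]12
F4 | step 19 | C15 lactol (C15 epimers) | CC(=O)O[C@@H]1C[C@@H](C)[C@]2(CC[C@@]3(CC(O)OC3)O2)[C@@]2(C)CCCC(C)(C)[C@H]12
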